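Everything rests on cutting the O1–C2 bonds of the two outer dihydrobenzofurans: the one fused to the styryl-bearing ring A and the one that carries the 3,5-dihydroxyphenyl ring D. Both are trans and both are 2R,3R, so one chiral Brønsted acid can write both. In one operation it places a proton on each future C3 and lets the neighbouring phenol oxygen close on the 4-methoxybenzylic C2: two rings, two C–O bonds, four stereocentres. The precursor is the enantiopure 2S,3S central dihydrobenzofuran, drawn from (2S)-naringenin, that bears two 2-(1,2-diarylvinyl)phenol units, one at C4 and one within its C3 aryl group, with chlorine marking the later styryl position.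

Key step: step 18

Remarks on the chemistry
- Assumption: (2S)-naringenin is bought as the single enantiomer. Its optical purity is to be checked by chiral HPLC at 1 and again at 2.
- The styryl position of ring A is held by chlorine, because a bromide there would compete with the aryl triflate in step 16. The couplings use the reactivity order iodide and aryl bromide, then aryl triflate, then aryl chloride.
- The two rings that supply the cyclising phenols are carried as symmetric resorcinol bis-MOM ethers, so each halogenation has only one productive position. Compounds 25 and 26 therefore carry a free spectator hydroxyl group on each of these rings.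
- Both alkenes of 25 are single Z isomers, fixed by syn-hydrostannation and couplings with retention.
- The methyl ethers are cleaved before the stilbene is built, since a 3-aryl-4-styryl-dihydrobenzofuran cyclises under the acidic conditions of ether cleavage.

Step 1
Reactants: 1 (2S)-naringenin
Product: 2 (2S)-5-hydroxy-7-methoxy-2-(4-methoxyphenyl)chroman-4-one
Conditions: TMSCHN2 (excess), MeOH/CH2Cl2, 0 °C to rt
Reagents that add atoms: (trimethylsilyl)diazomethane, C[Si](C)(C)C=[N+]=[N-]
Why: Diazoalkane O-methylation of phenols needs no base, so the 7- and 4'-hydroxyl groups are etherified while the 5-hydroxyl group stays locked in its hydrogen bond to the ketone, and no phenoxide arises that could open the pyranone ring and racemise C2.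

Step 2
Reactants: 2 (2S)-5-hydroxy-7-methoxy-2-(4-methoxyphenyl)chroman-4-one
Product: 3 (2S)-7-methoxy-2-(4-methoxyphenyl)-4-oxochroman-5-yl triflate
Conditions: Tf2O, pyridine, CH2Cl2, −10 °C
Reagents that add atoms: triflic anhydride, O=S(=O)(OS(=O)(=O)C(F)(F)F)C(F)(F)F
Why: Sulfonylation of the last phenol turns the former 5-oxygen into the coupling handle for C4 of the central ring, and cold pyridine is too weak a base to start the retro-oxa-Michael opening that would erode C2.

Step 3
Reactants: 3 (2S)-7-methoxy-2-(4-methoxyphenyl)-4-oxochroman-5-yl triflate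
Product: 4 methyl (2S,3S)-6-methoxy-2-(4-methoxyphenyl)-4-(triflyloxy)-2,3-dihydrobenzofuran-3-carboxylate (trans)
Conditions: PhI(OAc)2, H2SO4, HC(OMe)3, rt
Reagents that add atoms: trimethyl orthoformate, COC(OC)OC
Why: Oxidative ring contraction of flavanones with trivalent iodine in trimethyl orthoformate: the enol ether is attacked at C3 by the iodane, ring carbon C4a shifts from the ketal carbon to C3 as iodobenzene leaves, C2 is not touched, and the new C3 centre comes out trans to the C2 aryl group, although it is erased again in step 7.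

Step 4
Reactants: 4 methyl (2S,3S)-ester
Product: 5 (2S,3S)-6-methoxy-2-(4-methoxyphenyl)-4-(triflyloxy)-2,3-dihydrobenzofuran-3-carboxylic acid
Conditions: Me3SnOH, 1,2-dichloroethane, 80 °C; 1 M HCl wash
Reagents that add atoms: trimethyltin hydroxide, C[Sn](C)(C)O
Why: Ester cleavage with trimethyltin hydroxide is a near-neutral hydrolysis that spares the aryl triflate and avoids the enolate from which this β-aryloxy ester would open by E1cB elimination.

Step 5
Reactants: 5 (2S,3S)-acid
Product: 6 1,3-dioxoisoindolin-2-yl (2S,3S)-6-methoxy-2-(4-methoxyphenyl)-4-(triflyloxy)-2,3-dihydrobenzofuran-3-carboxylate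
Conditions: N-hydroxyphthalimide, DIC, DMAP (cat.), CH2Cl2, rt
Reagents that add atoms: N-hydroxyphthalimide, O=C1c2ccccc2C(=O)N1O
Why: Carbodiimide (Steglich-type) esterification gives the redox-active ester needed for radical decarboxylation.

Step 6
Reactants: 7 5-bromoresorcinol
Product: 8 1-bromo-3,5-bis(methoxymethoxy)benzene
Conditions: MOMCl, i-Pr2NEt, CH2Cl2, 0 °C to rt
Reagents that add atoms: chloromethyl methyl ether, COCCl
Why: Williamson-type acetal protection of both phenols keeps the ring symmetric and electron-rich and gives small ethers that are inert to organometallics and palladium and can later be removed without protic acid.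

Step 7
Reactants: 6 redox-active ester; 8 1-bromo-3,5-bis(methoxymethoxy)benzene
Product: 11 (2S,3S)-3-[3,5-bis(methoxymethoxy)phenyl]-6-methoxy-2-(4-methoxyphenyl)-2,3-dihydrobenzofuran-4-yl triflate, via aryllithium 9 (not isolated), via arylzinc chloride 10 (not isolated)
Conditions: 8, n-BuLi, THF, −78 °C; ZnCl2, −78 °C to rt; then 6, NiCl2·dme (20 mol%), 4,4'-di-tert-butyl-2,2'-bipyridine (40 mol%), THF/DMF, rt; aq NH4Cl
Reagents that add atoms: none
Why: Nickel-catalysed decarboxylative Negishi arylation of a redox-active ester: single-electron reduction releases CO2 and phthalimide anion, the planar benzylic C3 radical is taken up by aryl-nickel on the face away from the C2 aryl group, and reductive elimination sets C3 as S in the trans ring, while electron transfer to the ester at room temperature is far faster than insertion of bipyridine-ligated nickel into the hindered aryl triflate.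

Step 8
Reactants: 11 (2S,3S)-3-aryl triflate
Product: 12 (2S,3R)-3-[2-bromo-3,5-bis(methoxymethoxy)phenyl]-6-methoxy-2-(4-methoxyphenyl)-2,3-dihydrobenzofuran-4-yl triflate (trans; the C3 descriptor changes through priorities only)
Conditions: NBS (1.0 equiv), MeCN, −20 to 0 °C
Reagents that add atoms: N-bromosuccinimide, O=C1CCC(=O)N1Br
Why: Electrophilic aromatic bromination goes to the most electron-rich ring, the resorcinol diether, at the position para to one OMOM group and next to the benzylic carbon, which exists twice by symmetry, whereas the benzofuran ring is switched off by its triflate and the anisyl ring has only one donor.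

Step 9
Reactants: 12 bromide; 13 1-ethynyl-4-methoxybenzene
Product: 14 (2S,3S)-3-{3,5-bis(methoxymethoxy)-2-[(4-methoxyphenyl)ethynyl]phenyl}-6-methoxy-2-(4-methoxyphenyl)-2,3-dihydrobenzofuran-4-yl triflate
Conditions: Pd(PhCN)2Cl2, P(t-Bu)3, CuI, HN(i-Pr)2, dioxane, rt to 45 °C
Reagents that add atoms: none
Why: Sonogashira coupling: the slim alkyne carbon is the safest partner for a bromide flanked on both sides, and the monoligated palladium formed from P(t-Bu)3 adds to the C–Br bond while it leaves the aryl triflate alone.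

Step 10
Reactants: 14 alkyne
Product: 16 (2S,3S)-3-{2-[(E)-1-iodo-2-(4-methoxyphenyl)vinyl]-3,5-bis(methoxymethoxy)phenyl}-6-methoxy-2-(4-methoxyphenyl)-2,3-dihydrobenzofuran-4-yl triflate, via vinylstannane 15 (not isolated)
Conditions: Bu3SnH, PdCl2(PPh3)2 (cat.), THF, rt; then I2, 0 °C
Reagents that add atoms: iodine, II
Why: Palladium-catalysed syn-hydrostannation of an unsymmetrical diarylalkyne puts tin on the alkyne carbon next to the ortho-substituted aryl group (ortho-directing effect), which fixes a regiochemistry that hydroboration of a 3,5-dimethoxyphenyl/4-methoxyphenyl alkyne could not guarantee, and iododestannylation then proceeds with retention.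

Step 11
Reactants: 16 vinyl iodide; 17 3,5-dimethoxyphenylboronic acid
Product: 18 (2S,3S)-3-{2-[(Z)-1-(3,5-dimethoxyphenyl)-2-(4-methoxyphenyl)vinyl]-3,5-bis(methoxymethoxy)phenyl}-6-methoxy-2-(4-methoxyphenyl)-2,3-dihydrobenzofuran-4-yl triflate
Conditions: Pd2(dba)3, P(t-Bu)3, K3PO4, THF/H2O, rt
Reagents that add atoms: none
Why: Suzuki-Miyaura coupling with retention of geometry, in which an unhindered boronic acid meets the crowded carbon, the vinyl iodide reacts at room temperature, and Pd/P(t-Bu)3 again ignores the triflate, so that no nucleophilic carbon ever sits in the same molecule as an activated C4–O bond.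

Step 12
Reactants: 19 5-chlororesorcinol
Product: 20 1-chloro-3,5-bis(methoxymethoxy)benzene
Conditions: MOMCl, i-Pr2NEt, CH2Cl2, 0 °C to rt
Reagents that add atoms: chloromethyl methyl ether, COCCl
Why: The same acetal protection as in step 6 gives a symmetric, activated ring whose chlorine waits for the final Heck reaction.

Step 13
Reactants: 20 1-chloro-3,5-bis(methoxymethoxy)benzene
Product: 21 1-chloro-2-iodo-3,5-bis(methoxymethoxy)benzene
Conditions: NIS, MeCN, 0 °C to rt
Reagents that add atoms: N-iodosuccinimide, O=C1CCC(=O)N1I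
Why: Electrophilic aromatic iodination takes the position para to one OMOM group and ortho to the other, beside chlorine, which exists twice by symmetry, in preference to the more crowded position between the two OMOM groups.

Step 14
Reactants: 21 aryl iodide; 13 1-ethynyl-4-methoxybenzene
Product: 22 1-chloro-3,5-bis(methoxymethoxy)-2-[(4-methoxyphenyl)ethynyl]benzene
Conditions: PdCl2(PPh3)2, CuI, Et3N, THF, 50 °C
Reagents that add atoms: none
Why: Sonogashira coupling occurs at the C–I bond only, the C–Cl bond being inert to PdCl2(PPh3)2, and the slim alkyne tolerates the two ortho substituents.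

Step 15
Reactants: 22 diarylalkyne
Product: 23 (E)-tributyl{1-[2-chloro-4,6-bis(methoxymethoxy)phenyl]-2-(4-methoxyphenyl)vinyl}stannane
Conditions: Bu3SnH, PdCl2(PPh3)2 (cat.), THF, rt
Reagents that add atoms: tributyltin hydride, CCCC[SnH](CCCC)CCCC
Why: Palladium-catalysed syn-hydrostannation under the ortho-directing effect places tin geminal to the doubly ortho-substituted chlororesorcinol ring and cis to the new vinylic hydrogen, which gives one regio- and stereoisomer with the least crowded metal position.

Step 16
Reactants: 18 aryl triflate; 23 vinylstannane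
Product: 24 (2S,3S)-4-{(Z)-1-[2-chloro-4,6-bis(methoxymethoxy)phenyl]-2-(4-methoxyphenyl)vinyl}-3-{2-[(Z)-1-(3,5-dimethoxyphenyl)-2-(4-methoxyphenyl)vinyl]-3,5-bis(methoxymethoxy)phenyl}-6-methoxy-2-(4-methoxyphenyl)-2,3-dihydrobenzofuran
Conditions: Pd(PPh3)4, CuCl, LiCl, DMSO, 60 °C
Reagents that add atoms: none
Why: CuCl/LiCl-accelerated Stille coupling is the established answer to congested 1-substituted vinylstannanes and aryl triflates, it keeps the alkene geometry, Pd(PPh3)4 does not touch the aryl chloride, and the copper-assisted transfer of the vinyl group should outrun an intramolecular Heck insertion into the neighbouring alkene.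

Step 17
Reactants: 24 tetrakis-MOM ether
Product: 25 (2S,3S)-4-[(Z)-1-(2-chloro-4,6-dihydroxyphenyl)-2-(4-methoxyphenyl)vinyl]-3-{2-[(Z)-1-(3,5-dimethoxyphenyl)-2-(4-methoxyphenyl)vinyl]-3,5-dihydroxyphenyl}-6-methoxy-2-(4-methoxyphenyl)-2,3-dihydrobenzofuran (bis(triarylethylene) precursor)
Conditions: TMSOTf, 2,2'-bipyridyl, CH2Cl2, 0 °C to rt; then H2O
Reagents that add atoms: none
Why: Cleavage of aromatic MOM ethers with TMSOTf and 2,2'-bipyridyl runs through silyl ethers and a bipyridinium acetal under weakly basic conditions, so no free acid is present that could start an uncatalysed and unselective closure of the electron-rich alkenes.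

Step 18
Reactants: 25 bis(triarylethylene) precursor
Product: 26 central (2S,3S)-6-methoxy-2-(4-methoxyphenyl)-2,3-dihydrobenzofuran bearing at C4 the C3 of a (2R,3R)-4-chloro-6-hydroxy-2-(4-methoxyphenyl)-2,3-dihydrobenzofuran and at C3 the C4 of a (2R,3R)-3-(3,5-dimethoxyphenyl)-6-hydroxy-2-(4-methoxyphenyl)-2,3-dihydrobenzofuran
Conditions: chiral imidodiphosphorimidate (IDPi) Brønsted acid, BINOL-derived, bulky 3,3'-aryl groups, N-triflyl core (10 mol%; enantiomer picked on a model 2-(1,2-diarylvinyl)phenol), CHCl3, 2 mM, 5 Å molecular sieves, −20 °C to rt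
Reagents that add atoms: none
Why: Proposed new method: the confined acid transfers its proton to the diaryl-substituted alkene carbon (future C3) of each 2-(1,2-diarylvinyl)phenol, which gives a 4-methoxybenzylic cation held as a contact ion pair with the chiral anion, and the ortho phenol oxygen captures it at C2; the closest known reaction types are the acid-mediated cyclisation of 2-hydroxystilbenes to 2-aryl-2,3-dihydrobenzofurans and the imidodiphosphorimidate-catalysed asymmetric intramolecular hydroalkoxylation of alkenes. Each of the two rings closes in a formally 5-endo-trig mode, which is open here because a discrete cation and not the alkene is attacked. C3 of each new ring is controlled by the catalyst, which either selects the alkene face in the proton transfer or, since proton loss is fast and reversible, selects the faster-closing of the two diastereomeric ion pairs, so that the alkene geometry loses its weight and one catalyst enantiomer can write R at both centres. C2 of each new ring is controlled by its neighbour C3, the oxygen approaching anti to the C3 aryl group to give the trans ring, which is also the more stable one. The step needs protonation at the diaryl carbon and O-capture instead of C-capture: protonation at the other alkene carbon gives a diarylmethyl cation that oxygen could reach only through a four-membered ring and that simply reverts, only the ortho hydroxyl groups can reach C2, and low temperature, high dilution and the narrow catalyst pocket hold back Friedel-Crafts attack by the resorcinol rings. Ionisation of the existing O1–C2 bond of the central ring is harmless, because its untouched C3 steers reclosure back to the trans 2S,3S ring.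

Step 19
Reactants: 26 tris(dihydrobenzofuran) hexamethyl ether
Product: 28 octaacetate of the chloro tris(dihydrobenzofuran), via octaphenol 27 (not isolated)
Conditions: BBr3 (20 equiv), CH2Cl2, −78 to 0 °C; ice-water work-up; crude 27, Ac2O, pyridine, DMAP (cat.), CH2Cl2, rt
Reagents that add atoms: acetic anhydride, CC(=O)OC(C)=O
Why: Lewis-acid cleavage of the six aryl methyl ethers followed by peracetylation is run while no acid-sensitive stilbene is present, the excess BBr3 ties up the para oxygen donors so that O1–C2 ionisation is disfavoured, and any ring that does open recloses trans under the control of its own C3.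

Step 20
Reactants: 29 caffeic acid
Product: 31 3,4-diacetoxystyrene, via 4-vinylcatechol 30 (not isolated)
Conditions: Et3N, DMF, 100 °C; then Ac2O, rt
Reagents that add atoms: acetic anhydride, CC(=O)OC(C)=O
Why: Amine-promoted thermal decarboxylation of a 4-hydroxycinnamic acid through its quinone methide tautomer gives the vinylcatechol, which is acetylated in the same flask before it can polymerise or oxidise.

Step 21
Reactants: 28 octaacetate aryl chloride; 31 3,4-diacetoxystyrene
Product: 32 decaacetate of the target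
Conditions: Pd(P(t-Bu)3)2 (10 mol%), Cy2NMe, BHT (trace), dioxane, 110 °C
Reagents that add atoms: none
Why: Mizoroki-Heck reaction of an aryl chloride, for which the bulky and electron-rich Pd(P(t-Bu)3)2 with Cy2NMe is the established system, proceeds by syn-insertion at the unsubstituted alkene carbon and syn-β-hydride elimination to the E-stilbene, and the acetates are inert to the hindered amine.

Step 22
Reactants: 32 decaacetate
Product: 33 CNP0099535.1 (target)
Conditions: NH3 (7 M in MeOH), argon, 0 °C to rt
Reagents that add atoms: none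
Why: Aminolysis of aryl acetates is fast under mild, non-acidic conditions that touch neither the stilbene nor the six stereocentres, and exclusion of air protects the catechol.

Compound list
1 | (2S)-naringenin | O=C1C[C@@H](c2ccc(O)cc2)Oc2cc(O)cc(O)c12 | starting material
2 | (2S)-5-hydroxy-7-methoxy-2-(4-methoxyphenyl)chroman-4-one | O=C1C[C@@H](c2ccc(OC)cc2)Oc2cc(OC)cc(O)c12 | intermediate
3 | (2S)-7-methoxy-2-(4-methoxyphenyl)-4-oxochroman-5-yl triflate | O=C1C[C@@H](c2ccc(OC)cc2)Oc2cc(OC)cc(OS(=O)(=O)C(F)(F)F)c12 | intermediate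
4 | methyl (2S,3S)-6-methoxy-2-(4-methoxyphenyl)-4-(triflyloxy)-2,3-dihydrobenzofuran-3-carboxylate | COc1ccc([C@H]2Oc3cc(OC)cc(OS(=O)(=O)C(F)(F)F)c3[C@@H]2C(=O)OC)cc1 | intermediate
5 | (2S,3S)-6-methoxy-2-(4-methoxyphenyl)-4-(triflyloxy)-2,3-dihydrobenzofuran-3-carboxylic acid | COc1ccc([C@H]2Oc3cc(OC)cc(OS(=O)(=O)C(F)(F)F)c3[C@@H]2C(=O)O)cc1 | intermediate
6 | N-hydroxyphthalimide ester of 5 | COc1ccc([C@H]2Oc3cc(OC)cc(OS(=O)(=O)C(F)(F)F)c3[C@@H]2C(=O)ON2C(=O)c3ccccc3C2=O)cc1 | intermediate
7 | 5-bromoresorcinol | Oc1cc(O)cc(Br)c1 | starting material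
8 | 1-bromo-3,5-bis(methoxymethoxy)benzene | COCOc1cc(Br)cc(OCOC)c1 | intermediate
9 | 3,5-bis(methoxymethoxy)phenyllithium | [Li]c1cc(OCOC)cc(OCOC)c1 | intermediate (not isolated)
10 | 3,5-bis(methoxymethoxy)phenylzinc chloride | Cl[Zn]c1cc(OCOC)cc(OCOC)c1 | intermediate (not isolated)
11 | (2S,3S)-3-[3,5-bis(methoxymethoxy)phenyl]-6-methoxy-2-(4-methoxyphenyl)-2,3-dihydrobenzofuran-4-yl triflate | COc1ccc([C@H]2Oc3cc(OC)cc(OS(=O)(=O)C(F)(F)F)c3[C@@H]2c2cc(OCOC)cc(OCOC)c2)cc1 | intermediate
12 | (2S,3R)-3-[2-bromo-3,5-bis(methoxymethoxy)phenyl]-6-methoxy-2-(4-methoxyphenyl)-2,3-dihydrobenzofuran-4-yl triflate | COc1ccc([C@H]2Oc3cc(OC)cc(OS(=O)(=O)C(F)(F)F)c3[C@@H]2c2cc(OCOC)cc(OCOC)c2Br)cc1 | intermediate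
13 | 1-ethynyl-4-methoxybenzene | C#Cc1ccc(OC)cc1 | starting material
14 | (2S,3S)-3-{3,5-bis(methoxymethoxy)-2-[(4-methoxyphenyl)ethynyl]phenyl}-6-methoxy-2-(4-methoxyphenyl)-2,3-dihydrobenzofuran-4-yl triflate | COc1ccc([C@H]2Oc3cc(OC)cc(OS(=O)(=O)C(F)(F)F)c3[C@@H]2c2cc(OCOC)cc(OCOC)c2C#Cc2ccc(OC)cc2)cc1 | intermediate
15 | (E)-1-tributylstannyl alkene from 14 (tin geminal to the resorcinol ring) | COc1ccc([C@H]2Oc3cc(OC)cc(OS(=O)(=O)C(F)(F)F)c3[C@@H]2c2cc(OCOC)cc(OCOC)c2/C(=C\c2ccc(OC)cc2)[Sn](CCCC)(CCCC)CCCC)cc1 | intermediate (not isolated)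
16 | (2S,3S)-3-{2-[(E)-1-iodo-2-(4-methoxyphenyl)vinyl]-3,5-bis(methoxymethoxy)phenyl}-6-methoxy-2-(4-methoxyphenyl)-2,3-dihydrobenzofuran-4-yl triflate | COc1ccc([C@H]2Oc3cc(OC)cc(OS(=O)(=O)C(F)(F)F)c3[C@@H]2c2cc(OCOC)cc(OCOC)c2/C(I)=C\c2ccc(OC)cc2)cc1 | intermediate
17 | 3,5-dimethoxyphenylboronic acid | COc1cc(OC)cc(B(O)O)c1 | starting material
18 | (2S,3S)-3-{2-[(Z)-1-(3,5-dimethoxyphenyl)-2-(4-methoxyphenyl)vinyl]-3,5-bis(methoxymethoxy)phenyl}-6-methoxy-2-(4-methoxyphenyl)-2,3-dihydrobenzofuran-4-yl triflate | COc1ccc([C@H]2Oc3cc(OC)cc(OS(=O)(=O)C(F)(F)F)c3[C@@H]2c2cc(OCOC)cc(OCOC)c2/C(=C\c2ccc(OC)cc2)c2cc(OC)cc(OC)c2)cc1 | intermediate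
19 | 5-chlororesorcinol | Oc1cc(O)cc(Cl)c1 | starting material
20 | 1-chloro-3,5-bis(methoxymethoxy)benzene | COCOc1cc(Cl)cc(OCOC)c1 | intermediate
21 | 1-chloro-2-iodo-3,5-bis(methoxymethoxy)benzene | COCOc1cc(Cl)c(I)c(OCOC)c1 | intermediate
22 | 1-chloro-3,5-bis(methoxymethoxy)-2-[(4-methoxyphenyl)ethynyl]benzene | COCOc1cc(Cl)c(C#Cc2ccc(OC)cc2)c(OCOC)c1 | intermediate
23 | (E)-tributyl{1-[2-chloro-4,6-bis(methoxymethoxy)phenyl]-2-(4-methoxyphenyl)vinyl}stannane | COCOc1cc(Cl)c(/C(=C\c2ccc(OC)cc2)[Sn](CCCC)(CCCC)CCCC)c(OCOC)c1 | intermediate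
24 | tetrakis-MOM ether of 25 | COc1ccc([C@H]2Oc3cc(OC)cc(/C(=C/c4ccc(OC)cc4)c4c(Cl)cc(OCOC)cc4OCOC)c3[C@@H]2c2cc(OCOC)cc(OCOC)c2/C(=C\c2ccc(OC)cc2)c2cc(OC)cc(OC)c2)cc1 | intermediate
25 | bis(triarylethylene) precursor, central ring 2S,3S, both alkenes Z | COc1ccc([C@H]2Oc3cc(OC)cc(/C(=C/c4ccc(OC)cc4)c4c(Cl)cc(O)cc4O)c3[C@@H]2c2cc(O)cc(O)c2/C(=C\c2ccc(OC)cc2)c2cc(OC)cc(OC)c2)cc1 | intermediate
26 | chloro tris(dihydrobenzofuran) hexamethyl ether, central ring 2S,3S, outer rings 2R,3R | COc1ccc([C@H]2Oc3cc(OC)cc([C@@H]4c5c(Cl)cc(O)cc5O[C@H]4c4ccc(OC)cc4)c3[C@@H]2c2cc(O)cc3c2[C@@H](c2cc(OC)cc(OC)c2)[C@H](c2ccc(OC)cc2)O3)cc1 | intermediate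
27 | chloro tris(dihydrobenzofuran) octaphenol | Oc1ccc([C@H]2Oc3cc(O)cc([C@@H]4c5c(Cl)cc(O)cc5O[C@H]4c4ccc(O)cc4)c3[C@@H]2c2cc(O)cc3c2[C@@H](c2cc(O)cc(O)c2)[C@H](c2ccc(O)cc2)O3)cc1 | intermediate (not isolated)
28 | octaacetate of 27 | CC(=O)Oc1ccc([C@H]2Oc3cc(OC(C)=O)cc([C@@H]4c5c(Cl)cc(OC(C)=O)cc5O[C@H]4c4ccc(OC(C)=O)cc4)c3[C@@H]2c2cc(OC(C)=O)cc3c2[C@@H](c2cc(OC(C)=O)cc(OC(C)=O)c2)[C@H](c2ccc(OC(C)=O)cc2)O3)cc1 | intermediate
29 | caffeic acid | OC(=O)/C=C/c1ccc(O)c(O)c1 | starting material
30 | 4-vinylcatechol | C=Cc1ccc(O)c(O)c1 | intermediate (not isolated)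
31 | 3,4-diacetoxystyrene | C=Cc1ccc(OC(C)=O)c(OC(C)=O)c1 | intermediate
32 | decaacetate of the target | CC(=O)Oc1ccc([C@H]2Oc3cc(OC(C)=O)cc([C@@H]4c5c(/C=C/c6ccc(OC(C)=O)c(OC(C)=O)c6)cc(OC(C)=O)cc5O[C@H]4c4ccc(OC(C)=O)cc4)c3[C@@H]2c2cc(OC(C)=O)cc3c2[C@@H](c2cc(OC(C)=O)cc(OC(C)=O)c2)[C@H](c2ccc(OC(C)=O)cc2)O3)cc1 | intermediate
33 | CNP0099535.1 | Oc1ccc([C@H]2Oc3cc(O)cc([C@@H]4c5c(/C=C/c6ccc(O)c(O)c6)cc(O)cc5O[C@H]4c4ccc(O)cc4)c3[C@@H]2c2cc(O)cc3c2[C@@H](c2cc(O)cc(O)c2)[C@H](c2ccc(O)cc2)O3)cc1 | target

Total number of steps: 22. Longest linear sequence: 16 steps (steps 1–5, 7–11, 16–19, 21 and 22, from 1 to 33).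

Steps most likely to fail

1) Step 18.
- What may go wrong: proton transfer to the crowded alkenes may be too slow. Facial selectivity at one C3 may be poor where catalyst and central ring are mismatched. Selectivity may erode through reversible ring opening, or the cations may be lost to irreversible Friedel-Crafts capture by the resorcinol rings.
- Fallback: it sets out from 25, comes back at 26 and gives up catalyst control altogether. The known acid-mediated cyclisation of 2-hydroxystilbenes (TsOH in toluene or catalytic TfOH in CH2Cl2, 0 °C) closes both rings to the trans products under thermodynamic control.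
- Because the central ring is enantiopure, all stereoisomers are diastereomers. Compound 26 is then separated by preparative HPLC from the isomer with a 2S,3S ring on the ring A side F1, the isomer with a 2S,3S ring on the ring D side F2 and the isomer with both outer rings 2S,3S F3. These three are returned to the acid for re-equilibration.

2) Step 3.
- What may go wrong: migration of the electron-rich 4-methoxyphenyl group from C2 to C3, or loss of H-2, may outrun the shift of the ring carbon that the triflate has made electron-poor.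
- Fallback: it sets out from 3, comes back at 4 and replaces the oxidative shift by a Wolff ring contraction, in which only the ring carbon can migrate.
- Kinetic enolisation (LiHMDS, THF, −78 °C) and acylation with 2,2,2-trifluoroethyl trifluoroacetate give the 3-trifluoroacetyl ketone F4.
- Diazo transfer with MsN3 and Et3N in wet MeCN gives the 3-diazo ketone F5.
- Irradiation in MeOH gives the ring-contracted ketene. Its methanol adduct is protonated from the open face, mainly to the cis ester F6, and DBU in toluene equilibrates this to 4.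

3) Step 7.
- What may go wrong: the stabilised benzylic radical may escape nickel through dimerisation or hydrogen abstraction, or nickel may insert into the aryl triflate.
- Fallback: it sets out from 6, comes back at 11 and separates radical generation from C–C bond formation.
- Copper-catalysed decarboxylative borylation (B2pin2, Cu(acac)2, LiOH·H2O, MgCl2, dioxane/DMF, rt) gives the trans C3 pinacol boronic ester F7. Boron enters anti to the C2 aryl group.
- Aryllithium 9, made from 8 as in step 7, is added at −78 °C to give the lithium boronate complex F8.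
- NBS then triggers the stereoretentive 1,2-metallate shift onto the electron-rich ring. Loss of boron and bromine follows and delivers 11.

Further compounds
F1 | step 18 | diastereomer of 26 with the ring A side dihydrobenzofuran 2S,3S | COc1ccc([C@H]2Oc3cc(OC)cc([C@H]4c5c(Cl)cc(O)cc5O[C@@H]4c4ccc(OC)cc4)c3[C@@H]2c2cc(O)cc3c2[C@@H](c2cc(OC)cc(OC)c2)[C@H](c2ccc(OC)cc2)O3)cc1
F2 | step 18 | diastereomer of 26 with the ring D side dihydrobenzofuran 2S,3S | COc1ccc([C@H]2Oc3cc(OC)cc([C@@H]4c5c(Cl)cc(O)cc5O[C@H]4c4ccc(OC)cc4)c3[C@@H]2c2cc(O)cc3c2[C@H](c2cc(OC)cc(OC)c2)[C@@H](c2ccc(OC)cc2)O3)cc1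
F3 | step 18 | diastereomer of 26 with both outer dihydrobenzofurans 2S,3S | COc1ccc([C@H]2Oc3cc(OC)cc([C@H]4c5c(Cl)cc(O)cc5O[C@@H]4c4ccc(OC)cc4)c3[C@@H]2c2cc(O)cc3c2[C@H](c2cc(OC)cc(OC)c2)[C@@H](c2ccc(OC)cc2)O3)cc1
F4 | step 3 | (2S)-7-methoxy-2-(4-methoxyphenyl)-4-oxo-3-(trifluoroacetyl)chroman-5-yl triflate (C3 enolisable) | O=C1C(C(=O)C(F)(F)F)[C@@H](c2ccc(OC)cc2)Oc2cc(OC)cc(OS(=O)(=O)C(F)(F)F)c12
F5 | step 3 | (2R)-3-diazo-7-methoxy-2-(4-methoxyphenyl)-4-oxochroman-5-yl triflate (C2 unchanged in space, descriptor changes through priorities) | O=C1C(=[N+]=[N-])[C@@H](c2ccc(OC)cc2)Oc2cc(OC)cc(OS(=O)(=O)C(F)(F)F)c12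
F6 | step 3 | methyl (2S,3R)-6-methoxy-2-(4-methoxyphenyl)-4-(triflyloxy)-2,3-dihydrobenzofuran-3-carboxylate (cis) | COc1ccc([C@H]2Oc3cc(OC)cc(OS(=O)(=O)C(F)(F)F)c3[C@H]2C(=O)OC)cc1
F7 | step 7 | (2S,3S)-6-methoxy-2-(4-methoxyphenyl)-3-(4,4,5,5-tetramethyl-1,3,2-dioxaborolan-2-yl)-2,3-dihydrobenzofuran-4-yl triflate (trans) | COc1ccc([C@H]2Oc3cc(OC)cc(OS(=O)(=O)C(F)(F)F)c3[C@@H]2B2OC(C)(C)C(C)(C)O2)cc1
F8 | step 7 | lithium boronate complex of F7 with 9 | COc1ccc([C@H]2Oc3cc(OC)cc(OS(=O)(=O)C(F)(F)F)c3[C@@H]2[B-]2(c3cc(OCOC)cc(OCOC)c3)OC(C)(C)C(C)(C)O2)cc1.[Li+]
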